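**Plan**
- Retrosynthesis: remove the O9 tiglate and the O8 acetate. Then cut C1–C10 and C4–C5 together. This takes ring A apart into a crotonoylacetic acid unit (C1–C4, C15 and one extra carboxyl carbon) and leaves ring B as a cyclohexenol, which goes back to (+)-3-carene.
- Enabling feature: O9 on C9 stands cis to the C10–C1 bond, and C1 is α to the C2 ketone. One carbonyl carbon can therefore span O9 and C1 as a β-keto γ-lactone (O9–CO–C1–C10–C9) and leave later as CO2. The electron-rich C5=C10 alkene of ring B and the C2(=O)–C3=C4 enone have the right polarities for a radical relay C1→C10, then C5→C4.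
- Forward order: ring B is the six-membered ring of carene. C9 is oxygenated by allylic oxidation; opening the cyclopropane gives the C7 isopropenyl group and the enol ether that brings in O8. Then follow the ester tether, closure of the lactone ring and ring A in one operation, loss of CO2, acetate and tiglate.
- Stereochemistry: C7 comes from (+)-3-carene. C8 is set anti to C7, and C9 cis to C8 by hydride. C10, C5 and C4 are relayed from C9 through the tether.

Key step: step 7

Remark: eremophilane numbering is used throughout (ring A = C1–C5, C10; ring B = C5–C10; C14 on C5, C15 on C4, C11–C13 isopropenyl); β is the face of C14 and C15; commercial (+)-3-carene is taken as the (1S,6R) enantiomer.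

Step 1
Reactants: 1 (+)-3-carene
Product: 2 car-3-en-5-one [(1R,6S)-4,7,7-trimethylbicyclo[4.1.0]hept-3-en-2-one]
Conditions: t-BuOOH (decane), Cr(CO)6 (cat.), MeCN, 80 °C
Reagents that add atoms: tert-butyl hydroperoxide, CC(C)(C)OO
Why: Metal-catalysed allylic oxidation with a hydroperoxide: hydrogen abstraction is easiest at the ring CH2 (future C9) whose allyl radical reaches the methyl-bearing alkene carbon, oxygen is taken up at its secondary end, and the two stereocentres at the cyclopropane are not touched.

Step 2
Reactants: 2 car-3-en-5-one
Product: 4 triethylsilyl dienol ether [(S)-triethyl{[5-methyl-3-(prop-1-en-2-yl)cyclohexa-1,5-dien-1-yl]oxy}silane], via tertiary iodide 3 (not isolated)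
Conditions: Et3SiCl, NaI, MeCN/CH2Cl2, 0 °C; then DBU, 0 → 23 °C; pentane, cold aq. NaHCO3
Reagents that add atoms: chlorotriethylsilane, CC[Si](Cl)(CC)CC
Why: Ring opening of a cyclopropyl ketone by a silyl iodide (homoconjugate addition) followed by E2 elimination: O-silylation lets iodide break the external C8–C11 bond, which overlaps best with the carbonyl π system and ends at a tertiary carbon, DBU then removes one of the six methyl hydrogens to give the isopropenyl group, and C7 keeps the configuration it had in 1.

Step 3
Reactants: 4 triethylsilyl dienol ether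
Product: 6 (5R,6R)-3-methyl-5-(prop-1-en-2-yl)-6-(triethylsilyloxy)cyclohex-2-en-1-one, via silyloxy epoxide 5 (not isolated)
Conditions: mCPBA (1.0 equiv), NaHCO3, CH2Cl2, −20 → 0 °C
Reagents that add atoms: 3-chloroperbenzoic acid, OOC(=O)c1cccc(Cl)c1
Why: Rubottom oxidation: the peracid picks the silyl enol ether C8=C9 as the most electron-rich alkene and attacks the face opposite to the neighbouring C7 isopropenyl group, and the silyloxy epoxide opens with 1,4-shift of the silyl group to the new oxygen, which sets C8 trans to C7 and delivers O8 already protected.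

Step 4
Reactants: 6 silyloxy enone
Product: 7 (1S,5R,6R)-3-methyl-5-(prop-1-en-2-yl)-6-(triethylsilyloxy)cyclohex-2-en-1-ol (9α-OH, 8α-OSiEt3, 7β-isopropenyl)
Conditions: LiBH(s-Bu)3 (L-Selectride), THF, −78 °C; H2O/THF quench at −78 °C
Reagents that add atoms: none
Why: 1,2-Reduction of an enone by a bulky trialkylborohydride: the β-methyl group on C5 blocks conjugate reduction and the reagent attacks C9 along the equatorial path from the β face of the half-chair with the C7 and C8 substituents equatorial, which gives the pseudoaxial 9α-alcohol cis to O8.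

Step 5
Reactants: 8 (E)-crotonoyl chloride; 9 Meldrum's acid
Product: 10 5-[(E)-1-hydroxybut-2-en-1-ylidene]-2,2-dimethyl-1,3-dioxane-4,6-dione
Conditions: pyridine, CH2Cl2, 0 → 23 °C
Reagents that add atoms: none
Why: C-Acylation of Meldrum's acid by an acid chloride, which gives the enolised acyl derivative that serves as a store of the acylketene.

Step 6
Reactants: 7 allylic alcohol; 10 crotonoyl Meldrum's acid
Product: 12 (1S,5R,6R)-3-methyl-5-(prop-1-en-2-yl)-6-(triethylsilyloxy)cyclohex-2-en-1-yl (E)-3-oxohex-4-enoate, via crotonoylketene 11 (not isolated)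
Conditions: toluene, 90 °C
Reagents that add atoms: none
Why: Thermal fragmentation of the acyl Meldrum's acid (loss of acetone and CO2) gives the acylketene, which the hindered allylic alcohol traps under neutral conditions to form the β-keto ester without silyl migration or change at any stereocentre.

Step 7
Reactants: 12 β-keto ester
Product: 13 tricyclic β-keto γ-lactone (10βH-eremophil-11-en-2-one with 8α-OSiEt3 and a carbonyl bridge from C1 to O9 on the α face; H1, H9 and H10 all β)
Conditions: Mn(OAc)3·2H2O (2.5 equiv), degassed EtOH (0.01 M), 23 → 60 °C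
Reagents that add atoms: none
Why: Proposed new method: Mn(OAc)3 oxidises the enol of the β-keto ester to the electrophilic C1 radical, which adds to C10, the less substituted end of the electron-rich C5=C10 alkene (γ-lactone ring, 5-exo-trig), and the nucleophilic tertiary C5 radical then adds to C4, the β-carbon of the E-enone (ring A, 6-endo-trig), to leave an α-keto radical at C3 that takes a hydrogen atom from ethanol. The closest known reaction type is the oxidative free-radical cyclisation of unsaturated β-keto esters by trivalent manganese, which includes lactone-forming 5-exo closures of allylic acetoacetates and malonates and tandem closures through tertiary radicals; new is that the second acceptor is the enone of the same β-keto ester, so that the relay amounts to a formal [4+2] annulation of an unactivated alkene. C10 is set by the three-atom tether O9–C(=O)–C1, which can reach only the α face on which O9 stands (cis-fused lactone), and C1 ends with its hydrogen β because only that epimer lets the chain reach C5; this centre is erased in step 8. C5 is set because the chain on the equatorial C10–C1 bond can meet only the axial α lobe of the radical in the ring B chair that keeps the C7 and C8 substituents equatorial, which gives the cis-decalin with C14 β. C4 is set by the E geometry of the enone together with a chair-like closure about the staggered C5–C10 single bond, which places C15 equatorial on ring A and thus cis to C14, whereas a concerted cycloaddition through a boat would give the C4 epimer. The step needs chemoselectivity among three alkenes and between radical capture and ring closure: ring size and polarity secure the first (the isopropenyl group is reachable only through seven- or eight-membered rings, the enone repels the electrophilic C1 radical), and ethanol secures the second because its hydridic C–H bonds react fast with the electrophilic C3 radical and slowly with the nucleophilic C5 radical.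

Step 8
Reactants: 13 tricyclic β-keto γ-lactone
Product: 16 8α,9α-dihydroxy-10βH-eremophil-11-en-2-one, via keto acid 14 (not isolated), via silyl ether 15 (not isolated)
Conditions: LiCl, DMSO/H2O (20:1), 130 °C; cool; 1 M HCl, THF, 23 °C
Reagents that add atoms: none
Why: Krapcho-type neutral dealkoxycarbonylation of a β-keto lactone: water opens the acyl–oxygen bond (directly or through the acylketene), the β-keto acid loses CO2 so that the helper carbon and the C1 stereocentre vanish and O9–H is set free with retention, and dilute acid then cleaves the triethylsilyl ether.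

Step 9
Reactants: 16 diol
Product: 17 8α-acetoxy-9α-hydroxy-10βH-eremophil-11-en-2-one
Conditions: Ac2O (1.1 equiv), pyridine, CH2Cl2, 0 °C
Reagents that add atoms: acetic anhydride, CC(=O)OC(C)=O
Why: Hydroxyl-selective acylation: O8–H is equatorial and open, whereas O9–H is axial on ring B, lies under ring A next to the ring fusion and is partly tied up as the hemiketal with C2, so one equivalent of anhydride should take O8.

Step 10
Reactants: 17 monoacetate
Product: 18 target, (4S,5R,7R,8R,9S,10S)-8α-acetoxy-9α-tigloyloxy-10βH-eremophil-11-en-2-one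
Conditions: tigloyl chloride, Et3N, DMAP, ClCH2CH2Cl, 60 °C
Reagents that add atoms: (E)-2-methylbut-2-enoyl chloride (tigloyl chloride), ClC(=O)/C(C)=C/C
Why: DMAP-catalysed acylation by the acid chloride through the acylpyridinium ion, which is reactive enough for the hindered axial 9α-hydroxyl group, and the E-configured tiglate is the stable alkene isomer so that no isomerisation is to be feared.

**Compound list**
1 | (+)-3-carene, (1S,6R)-3,7,7-trimethylbicyclo[4.1.0]hept-3-ene | CC1=CC[C@@H]2[C@H](C1)C2(C)C | starting material
2 | car-3-en-5-one, (1R,6S)-4,7,7-trimethylbicyclo[4.1.0]hept-3-en-2-one | CC1=CC(=O)[C@@H]2[C@H](C1)C2(C)C | intermediate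
3 | (S)-triethyl{[3-(2-iodopropan-2-yl)-5-methylcyclohexa-1,5-dien-1-yl]oxy}silane | CC1=CC(O[Si](CC)(CC)CC)=C[C@H](C1)C(C)(C)I | intermediate
4 | (S)-triethyl{[5-methyl-3-(prop-1-en-2-yl)cyclohexa-1,5-dien-1-yl]oxy}silane | CC1=CC(O[Si](CC)(CC)CC)=C[C@H](C1)C(C)=C | intermediate
5 | C8–C9 silyloxy epoxide of 4, epoxide oxygen on the face opposite to the isopropenyl group | CC1=C[C@]2(O[Si](CC)(CC)CC)O[C@@H]2[C@H](C1)C(C)=C | intermediate
6 | (5R,6R)-3-methyl-5-(prop-1-en-2-yl)-6-(triethylsilyloxy)cyclohex-2-en-1-one | CC1=CC(=O)[C@H](O[Si](CC)(CC)CC)[C@H](C1)C(C)=C | intermediate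
7 | (1S,5R,6R)-3-methyl-5-(prop-1-en-2-yl)-6-(triethylsilyloxy)cyclohex-2-en-1-ol | CC1=C[C@H](O)[C@H](O[Si](CC)(CC)CC)[C@H](C1)C(C)=C | intermediate
8 | (E)-crotonoyl chloride | C/C=C/C(=O)Cl | starting material
9 | Meldrum's acid, 2,2-dimethyl-1,3-dioxane-4,6-dione | CC1(C)OC(=O)CC(=O)O1 | starting material
10 | 5-[(E)-1-hydroxybut-2-en-1-ylidene]-2,2-dimethyl-1,3-dioxane-4,6-dione | C/C=C/C(O)=C1C(=O)OC(C)(C)OC1=O | intermediate
11 | (E)-crotonoylketene, (4E)-hexa-1,4-diene-1,3-dione | C/C=C/C(=O)C=C=O | intermediate
12 | (1S,5R,6R)-3-methyl-5-(prop-1-en-2-yl)-6-(triethylsilyloxy)cyclohex-2-en-1-yl (E)-3-oxohex-4-enoate | CC1=C[C@H](OC(=O)CC(=O)/C=C/C)[C@H](O[Si](CC)(CC)CC)[C@H](C1)C(C)=C | intermediate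
13 | tricyclic β-keto γ-lactone (C1–CO–O9 bridge α, 8α-OSiEt3, cis-decalin) | C=C(C)[C@H]1C[C@@]2(C)[C@@H]3[C@H](C(=O)C[C@@H]2C)C(=O)O[C@@H]3[C@@H]1O[Si](CC)(CC)CC | intermediate
14 | 9α-hydroxy-2-oxo-8α-(triethylsilyloxy)-10βH-eremophil-11-ene-1-carboxylic acid | C=C(C)[C@H]1C[C@@]2(C)[C@H]([C@@H](C(=O)O)C(=O)C[C@@H]2C)[C@H](O)[C@@H]1O[Si](CC)(CC)CC | intermediate
15 | 9α-hydroxy-8α-(triethylsilyloxy)-10βH-eremophil-11-en-2-one | C=C(C)[C@H]1C[C@@]2(C)[C@H](CC(=O)C[C@@H]2C)[C@H](O)[C@@H]1O[Si](CC)(CC)CC | intermediate
16 | 8α,9α-dihydroxy-10βH-eremophil-11-en-2-one | C=C(C)[C@H]1C[C@@]2(C)[C@H](CC(=O)C[C@@H]2C)[C@H](O)[C@@H]1O | intermediate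
17 | 8α-acetoxy-9α-hydroxy-10βH-eremophil-11-en-2-one | C=C(C)[C@H]1C[C@@]2(C)[C@H](CC(=O)C[C@@H]2C)[C@H](O)[C@@H]1OC(C)=O | intermediate
18 | 8α-acetoxy-9α-tigloyloxy-10βH-eremophil-11-en-2-one | C=C(C)[C@H]1C[C@@]2(C)[C@H](CC(=O)C[C@@H]2C)[C@H](OC(=O)/C(C)=C/C)[C@@H]1OC(C)=O | target

**Step count**
Total step count: 10. Longest linear sequence: 9 (steps 1–4 and 6–10).

**Steps most likely to fail**

Step 7.
- What may go wrong: the lactone closure may be slow because the ester prefers the rotamer that holds C1 away from C10. The first closure may run through the C1 epimer whose acyl chain points away from C5. The C5 radical may be oxidised by trivalent manganese before it reaches C4.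
- Fallback, from 12 back to 13: 12 is brominated at C1 (NBS, cat. Mg(ClO4)2, MeCN, 0 °C) to the α-bromo β-keto ester F1.
- Bromine atom-transfer radical cyclisation (Et3B/O2, Yb(OTf)3, CH2Cl2, −40 °C) closes only the lactone. It stores the C5 radical as the tertiary bromide F2, in which the C1 epimers equilibrate through the enol.
- (Me3Si)3SiH and AIBN in benzene at 80 °C then regenerate the C5 radical with no oxidant present, for a Giese-type 6-endo closure to 13.

Step 2.
- What may go wrong: loss of HI toward C7 may give the conjugated isopropylidene isomer. Cleavage of the internal cyclopropane bond may enlarge the ring. The cyclohexadiene may aromatise.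
- Fallback, from 2 back to 4: acid-catalysed hydration of the cyclopropyl ketone (10% aq. H2SO4, THF, 40 °C) gives the tertiary alcohol F3.
- Dehydration with SOCl2 in pyridine at 0 °C gives the enone F4.
- Kinetic deprotonation at C8 with LDA (THF, −78 °C) and O-silylation with Et3SiCl give 4.

Step 8.
- What may go wrong: O9 may recapture the opened acyl unit faster than water adds, and retro-Claisen cleavage of ring A may occur at the high temperature.
- Fallback, from 13 back to 15: transesterification with allyl alcohol (DMAP, toluene, 110 °C) opens the lactone to the allyl β-keto ester F5.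
- Pd(PPh3)4 and morpholine in THF at 23 °C (Tsuji–Trost deallylation with decarboxylation) then give 15 under neutral conditions. The acid treatment of step 8 completes the way to 16.

**Further compounds**
F1 | step 7 | α-bromo β-keto ester of 7 (C1 epimers) | CC1=C[C@H](OC(=O)C(Br)C(=O)/C=C/C)[C@H](O[Si](CC)(CC)CC)[C@H](C1)C(C)=C
F2 | step 7 | cis-fused α-crotonoyl γ-lactone with tertiary bromide at C5 (C1 and C5 epimers) | C=C(C)[C@H]1CC(C)(Br)[C@@H]2C(C(=O)/C=C/C)C(=O)O[C@@H]2[C@@H]1O[Si](CC)(CC)CC
F3 | step 2 | (S)-5-(2-hydroxypropan-2-yl)-3-methylcyclohex-2-en-1-one | CC1=CC(=O)C[C@H](C1)C(C)(C)O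
F4 | step 2 | (S)-3-methyl-5-(prop-1-en-2-yl)cyclohex-2-en-1-one | CC1=CC(=O)C[C@H](C1)C(C)=C
F5 | step 8 | allyl 9α-hydroxy-2-oxo-8α-(triethylsilyloxy)-10βH-eremophil-11-ene-1-carboxylate (C1 epimers) | C=C(C)[C@H]1C[C@@]2(C)[C@H](C(C(=O)OCC=C)C(=O)C[C@@H]2C)[C@H](O)[C@@H]1O[Si](CC)(CC)CC
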